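The data stem from a simulated flask with made-up constants, noise included.

A tempting error with a catalysed flask is to carry a percentage from one charge to another, as one may in an enzyme assay far below saturation. Write S for the concentration of starting material, reckoned as its charge minus the product read.

| setting | noon | winter | dawn | spring | summer |
|---|---|---|---|---|---|
| starting material | 0.400 M | 0.240 M | 0.400 M | 1.20 M | 0.130 M |
| partner | 0.480 M | 0.320 M | 0.480 M | 0.480 M | 0.960 M |
| free catalyst | 0.0120 M | 0.0120 M | 0.00600 M | 0.0120 M | 0.0120 M |
| time |  |  |  |  | 21 min |

- noon run (time / min: [product] / M): 3.0: 0.0545; 6.0: 0.1022; 9.0: 0.1416; 12: 0.1789; 15: 0.2064; 18: 0.2317; 21: 0.2520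
- winter run (time / min: [product] / M): 3.0: 0.0378; 6.0: 0.0679; 9.0: 0.0921; 12: 0.1140; 15: 0.1324; 18: 0.1478; 21: 0.1610
- dawn run (time / min: [product] / M): 3.0: 0.0299; 6.0: 0.0557; 9.0: 0.0778; 12: 0.1004; 15: 0.1187; 18: 0.1360; 21: 0.1520
- spring run (time / min: [product] / M): 3.0: 0.1051; 6.0: 0.1916; 9.0: 0.2629; 12: 0.3234; 15: 0.3699; 18: 0.4054; 21: 0.4302

(each reading ± 0.001 M)

1. the power of [partner] that the first rate follows, about the charge of the noon run; measure it at two percent of starting material made into product
2. the power of [starting material] that the first rate follows, about the charge of the noon run; measure it at two percent of starting material made into product (one fixed amount of product, the same in the runs compared)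
3. the winter run starts with 0.160 M less of starting material and of partner than the noon run, and with no product. Compared where both hold the same amount of starting material, once fifteen percent of what the winter run was charged with has turned into product, is the winter run faster, slower or alike (within a tenth)?
4. product in the summer run at 21 min, as a share of the starting material charged

- Overall: starting material + partner -> product, with free catalyst as catalyst.
- Constant volume, constant temperature.
- The analysis sees a species whether free or bound.
- An order is taken over about fifteen percent of the charge, up and down.

Two colleagues disagree about the summer run, which has a smaller charge of starting material than the earlier runs and twice the partner of noon. The first holds that the flask is pseudo-first-order in S, so the share turned at a given time does not depend on the charge. She has a ground: at 21 min noon has turned 63.0% and winter 67.1%, so between these two charges a share carries fairly well.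

The second looks at the first reading. At 3.0 min the spring run, with noon's partner and catalyst, has turned 8.76% of its charge, a smaller share than noon's 13.6%. Spring's product is 1.93 times noon's for 3.00 times the charge, which reads as a rate going with S to the power n = 0.598.

I side with the second and reckon as follows. If the rate goes as S to the power n, then θ, defined as S/0.400 M raised to the power 0.402 (1 minus n), falls at a steady pace for a given catalyst and partner, whatever the charge. Noon's θ goes from 1 to 0.670 in 21 min, so the clock rate, the average fall of θ per minute read from the noon run at its charge of catalyst and partner, is 0.0157 min⁻¹.

The summer run starts at θ = 0.636, so the same fall brings it to 0.307 at 21 min, which I reckon as 83.7% of its charge turned. The summer charge starts lower on this clock than noon's, so the same fall takes a larger share of it than noon's. The winter run, which holds less partner than noon, fell 0.293 against noon's 0.330, and the summer run holds more partner than noon, so I lean to thinking my estimate low.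

The forecast gives powers of 0 in partner and 0.75 in starting material, faster for winter and 68% for the summer run, because “summer behaves as first order”, which is the first colleague's same-share view.

The simulation gives powers of 0.25 in partner and 0.58 in starting material, winter faster, and 89.0% for the summer run, 5.3 percentage points above my estimate.

    free catalyst + partner ⇌ catalyst-reagent complex, settled at all times (6.860 M⁻¹)
    catalyst-reagent complex + starting material → product + free catalyst (22.98 M⁻¹ min⁻¹)
    free catalyst + partner → spent catalyst + partner (0.1530 M⁻¹ min⁻¹)
    2 starting material ⇌ idle substrate dimer, settled at all times (16.30 M⁻¹)

The step that pairs starting material into the idle substrate dimer has the constant 16.3 M⁻¹. Winter starts at θ = 0.814, and at noon's clock rate, turning half of its charge takes 12.6 min; the winter run reaches that point at 12.8 min.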